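The readings were generated by integration from invented constants, and the scatter is random.

Each L costs one G and each X two, so L + 2X counts the G spent. Birch's last reading gives 90.0% of the E charge, against 0.900 equiv of G, the limiting reagent, charged.

| flask | E | G | D | remark | time |
|---|---|---|---|---|---|
| birch | 0.10 M | 0.90 equiv | 1.9 mol% | run made earlier |  |
| oak | 0.10 M | 0.90 equiv | 0.95 mol% | run made earlier |  |
| larch | 0.10 M | 0.90 equiv | 1.4 mol% | run made earlier |  |
| Wednesday's | 0.10 M | 0.900 equiv | 1.9 mol% | a single well-mixed tank run continuously and read at steady state, 4.0 h in it on average |  |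
| Saturday's | 0.10 M (fed, over 3.20 h) | 0.900 equiv | 1.9 mol% | all but E at the start; E goes in evenly over 3.20 h, the run ends at 4.0 h | 4.0 h |
| Friday's | 0.10 M | 0.900 equiv | 1.9 mol% | a closed flask charged with all of it at once and left for 4.0 h | 4.0 h |
| Sunday's | 0.10 M | 0.900 equiv (fed, over 3.20 h) | 1.9 mol% | all but G at the start; G goes in evenly over 3.20 h, the run ends at 4.0 h | 4.0 h |

- birch (time / h: L / %, X / %): 0.200: 41, 11; 0.333: 43, 17; 0.500: 43, 17; 0.833: 43, 27; 1.33: 43, 24; 2.50: 42, 24
- oak (time / h: L / %, X / %): 0.667: 31, 18; 1.33: 27, 29; 2.00: 30, 34; 2.50: 25, 33; 3.00: 26, 28; 4.00: 25, 32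
- larch (time / h: L / %, X / %): 0.250: 34, 13; 0.833: 39, 25; 1.33: 36, 26; 2.00: 36, 26; 3.00: 35, 26; 4.00: 34, 27

(standard deviation of a reading: 2 percentage points)

- the stated concentrations are those of everything mixed, before any reaction; amounts are the same in each set-up
- the feed brings no volume worth counting
- the earlier runs were made in a closed, stirred flask

- the set-up with the highest share of L in all that became L or X, at the outlet or at the end ("none" if the first two lie within 2 percentage points) (Wednesday's / Saturday's / Friday's / Sunday's / none)
- share of L in all that became L or X, at the outlet or at the end, Wednesday's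
- share of L in all that became L or X, at the outlet or at the end, Saturday's
- share of L in all that became L or X, at the outlet or at the end, Friday's
- share of L in all that became L or X, at the outlet or at the end, Sunday's

If X comes from L, G enters both rates and should cancel from their ratio. So you keep one number for that race, with E, L and X as fractions of the E charge:

race number = 2(X/L) · E/(1 − E)

Birch ends at 0.589, oak at 1.93. Multiplied by its loading, oak's number is still larger than birch's, and oak's X levels off later, near 2.00 h against 0.833 h. Sunday's feed runs longer than either, 3.20 h, so I put Sunday's race number, oak's scaled to Sunday's loading, at no less than 0.966. Oak's own 1.93, at half Sunday's loading, I take as its ceiling.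

Now go round, because the race gives X/L from E and the G count gives E from the share:

E = 1 − G spent/(2 − share)

A larger race number gives a smaller share, so the floor serves the bound from above and the ceiling the bound from below.

Floor, round one, from birch's E of 34.0%: share 51.6%.

Floor, round two, from E of 39.3%: share 57.3%, the bound from above.

Ceiling, round one, from birch's E: share 34.8%.

Ceiling, round two, from E of 45.5%: share 46.4%.

Ceiling, round three, from E of 41.4%: share 42.3%, the bound from below.

Friday's repeats birch at 63.6%, 6.3 percentage points clear of that bracket, so I expect Friday's first.

The forecast gives 51%, 33%, 64% and 64% for Wednesday's, Saturday's, Friday's and Sunday's, best none, since “both steps are first order in G”. Its Sunday's figure stands above my bracket.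

The flasks give 44.8%, 35.8%, 63.1% and 53.7%, best Friday's; Sunday's falls inside the bracket.

    G + L → X (k = 0.546 M⁻¹ min⁻¹)
    D ⇌ Z (K = 1.60, k = 0.0244 min⁻¹)
    E + G + D → D + L (k = 567 M⁻² min⁻¹)

By 2.00 h Sunday's D stood at 39.0% of its charge with 11.9% of G present. From then to 4.00 h, X rose from 9.02% to 27.8% while L went from 27.5% to 32.2%. Sunday's race number ends at 1.15, above the floor of 0.966. The neighbour of Friday's charged with 0.025 M of E ends at race number 5.95 and share 38.7%.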